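Decide what to turn on Monday's flask with one quantity, the release constant.

| flask | starting material | gas | free catalyst | remark | time |
|---|---|---|---|---|---|
| Monday's | 1 mM | 0.041 mM (held) | 15 mol% | the very flask that is asked about, followed so far |  |
| Sunday's | 1 mM | 0.041 mM (held) | 22 mol% | run made earlier |  |
| flask | 1.0 mM | 0.041 mM (held) | 15 mol% |  | 8.0 min |

| run | time / min | product / % | starting material / % |
|---|---|---|---|
| Monday's | 0.333 | 0 | 72 |
| Monday's | 0.667 | 3 | 53 |
| Monday's | 1.00 | 7 | 37 |
| Monday's | 2.00 | 15 | 17 |
| Monday's | 4.00 | 36 | 3 |
| Sunday's | 0.667 | 4 | 40 |
| Sunday's | 1.33 | 12 | 14 |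
| Sunday's | 2.00 | 23 | 8 |
| Sunday's | 2.50 | 34 | 4 |
| Sunday's | 3.00 | 40 | 3 |

(scatter of a reading: 1.5 percentage points)

- at the start none of the gas is in solution

- teal: doubling the transfer coefficient of the gas, all else as stated
- violet: doubling the amount of free catalyst, all else as stated
- grey: doubling the saturation concentration of gas, all else as stated

* how much product there is at 8.0 min, in percent of the starting material charged
* the change that raises the amount of product at 8.0 min, in percent of the starting material charged most ("none" if none brings more than 2 percentage points) (teal / violet / grey / none)
* amount of product at 8.0 min, in percent of the starting material charged, after grey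

Call the unseen share whatever is neither starting material nor product. From 2.00 min to 4.00 min Monday's product gains 21 percentage points while that share averages 64.5 %. So read the release constant, the part of the share becoming product each minute, a pseudo-first-order constant, as 0.163 min⁻¹.

Turn time first. At 4.00 min, 64.0 % of Monday's flask is not yet product. Hold that amount up to 8.0 min and 22.3 % remains. Put the mean of start and end back in and 35.9 % remains; go round again and 31.5 % remains. The rounds close where each 4.00 min keeps 50.9 % of the remainder, so I reckon 67.4 % product.

Turn catalyst next. Sunday's constant reads 0.256 min⁻¹, faster than Monday's, at 1.57 times the constant for 1.47 times the catalyst. The constant rose with catalyst at equal gas, so I expect little from teal. Let violet stand as Monday's flask at twice the time, which gives 91.6 %. For grey, assume the constant doubles from 4.00 min on, which gives 83.4 %.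

The forecast says 66 % (60 % to 72 %), violet, and 86 % after grey (72 % to 92 %), higher than my grey figure: “Violet wins narrowly, and it is also the safer bet.”

The flask gives 67.4 % and violet. Violet adds 24 points, grey 22 points and teal 1.2 points, and grey ends at 89.4 %.

    starting material + free catalyst → free catalyst + open intermediate (k = 120 M⁻¹ s⁻¹)
    free catalyst + open intermediate ⇌ catalyst intermediate (K = 440 M⁻¹, k = 260 M⁻¹ s⁻¹)
    partner + catalyst intermediate → free catalyst + product (k = 1500 M⁻¹ s⁻¹)
    gas ⇌ partner, rate k4*(csat - [partner]) (kL = 0.540 s⁻¹)

The forecast holds, and a move of 5 points, at 17 mol% of free catalyst or at 8.92 min, takes the asked flask to about the forecast's top edge of 72 %. Now leave the same flask until 30 min. Keep 0.163 min⁻¹ and start again from 64.0 % at 4.00 min, with the remainder shrinking to 50.9 % every 4.00 min. That reckons 99.2 % product. The neighbour flask gives 99.6 %.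

The runs were computed for an exercise; the scatter is artificial.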